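You are asked how much product stands after 25 h in oak, ash and cedar, which differ in initiator loading, and how that amount moves along the row.

the same everywhere: starting material 0.80 M
- north-west: reagent 1.3 equiv; initiator 0.93 mol%; run made earlier
- south-west: reagent 1.3 equiv; initiator 1.6 mol%; run made earlier
- south: reagent 1.3 equiv; initiator 2.9 mol%; run made earlier
- oak: reagent 1.30 equiv; initiator 0.8 mol%; time 25 h
- ash: reagent 1.30 equiv; initiator 1.5 mol%; time 25 h
- cedar: reagent 1.30 equiv; initiator 3 mol%; time 25 h

| run | time / h | product / % |
|---|---|---|
| north-west | 2.00 | 0.3 |
| north-west | 4.00 | 0.9 |
| north-west | 8.00 | 1.3 |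
| north-west | 12.0 | 1.2 |
| north-west | 25.0 | 1.5 |
| south-west | 2.00 | 0.3 |
| south-west | 4.00 | 2.4 |
| south-west | 8.00 | 0.9 |
| south-west | 12.0 | 3.0 |
| south-west | 25.0 | 2.6 |
| south | 2.00 | 1.0 |
| south | 4.00 | 2.0 |
| south | 8.00 | 4.1 |
| south | 12.0 | 4.3 |
| south | 25.0 | 5.1 |

(standard deviation of a reading: 0.5 percentage points)

- "hardly changes" means that all values lie within two and a half points (for a concentration: within two and a half percent of the largest)

- amount of product at the end, in percent of the starting material charged for oak, ash, cedar, in this order
- how that number moves from the first to the last of them (rises all the way / falls, then rises / rises, then falls / falls all the way / hardly changes)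

Start with the south run: it reads 4.1% at 8.00 h and 5.1% at 25.0 h, a gain of 1 percentage point over a long stretch, so the curve has nearly flattened and time is a poor variable here. Divide the rate of product formation by the rate at which initiator is used: that ratio may drift along a run, but integrated up to one end time it is a yield on initiator, in the spirit of a kinetic chain length, and it compares flasks at that time without a time course.

Summing the end readings of the earlier runs and dividing by the summed loadings gives 1.69 as g, the amount of product per amount of initiator charged. The scatter of the readings puts about 0.159 on g.

My own reckoning multiplies g by each loading, which gives 1.36% for oak, 2.54% for ash and 5.08% for cedar.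

The forecast reads the plateaus as “nearly proportional to initiator” and gives 1.4%, 2.6% and 5.1%, with the shape rises all the way. For ash it stands a little higher than my figure.

The simulation gives 1.44%, 2.68% and 5.22%, and the shape is rises all the way.

    initiator → 2 initiating radical (k = 2.70 × 10⁻⁵ s⁻¹)
    starting material + initiating radical → capped initiator + first chain carrier (k = 550 M⁻¹ s⁻¹)
    reagent + first chain carrier ⇌ product + second chain carrier (K = 0.930, k = 50.0 M⁻¹ s⁻¹)
    starting material + second chain carrier → by-product + first chain carrier (k = 69.0 M⁻¹ s⁻¹)
    first chain carrier → ended carrier (k = 36.0 s⁻¹)
    2 first chain carrier → ended chains (k = 7.00 × 10⁶ M⁻¹ s⁻¹)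
    2 reagent → homo dimer (k = 9.30 × 10⁻⁶ M⁻¹ s⁻¹)

In cedar g comes out at 1.74 and in oak at 1.80, so the proportional row stands. To break it, take away the reaction of first chain carrier to ended carrier, the largest single effect among those tested on cedar. Cedar then gives 42.7% instead of 5.22%, a g of 14.2. Taking away the reaction of first chain carrier to ended carrier gives 26.7% in oak, so g there reaches 33.4.

All runs stem from a simulated flask on assumed constants; noise was put on by code.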